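Readings and results were generated by integration for an exercise; noise was put on by code.

An easy step comes first: we compare how fast the runs start.

| flask | substrate | reagent in the second phase | remark | time | volume of the second phase over the first |
|---|---|---|---|---|---|
| blue | 0.42 M | 0.22 M | run made earlier |  |  |
| teal | 0.42 M | 0.88 M | run made earlier |  |  |
| grey | 0.21 M | 0.441 M | run made earlier |  |  |
| flask | 0.42 M | 0.441 M |  | 2.5 h | 0.50 |

- blue (time / h: target / %, substrate / %): 0.417: 10.2, 89.6; 0.833: 18.4, 80.8; 1.33: 24.8, 73.8; 1.50: 26.8, 71.8; 2.00: 30.5, 67.4; 2.50: 31.8, 64.6; 3.00: 32.6, 62.9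
- teal (time / h: target / %, substrate / %): 0.167: 15.6, 84.4; 0.500: 43.4, 54.6; 0.833: 57.8, 34.8; 1.33: 61.0, 19.9; 2.00: 49.3, 12.6; 2.50: 40.0, 10.2; 3.00: 32.5, 7.9
- grey (time / h: target / %, substrate / %): 0.250: 19.9, 80.1; 0.417: 33.4, 65.6; 0.833: 54.6, 40.2; 1.50: 59.5, 22.2; 3.00: 38.6, 12.2

(each reading ± 0.3 percentage points)

- in the second phase: reagent in the second phase; everything else is in the first
- charges count per volume of the first phase; a concentration in a rate is the amount of a species over the volume of its own phase; every rate counts per litre of the first phase
- what was read earlier has a scatter of 0.3 percentage points, one standard deviation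
- the earlier runs hold the two phases in the same ratio of volumes as the flask asked about

- amount of target at 2.5 h, in percent of the substrate charged
- part of the substrate charged that has reacted at 2.5 h

Up to its first reading the teal run makes target at 0.392 M h⁻¹ and the blue run, up to its own, at 0.103 M h⁻¹, a ratio of 3.81 for a ratio of 4.00 in the reagent charged. So we read the rate as pseudo-first-order in the reagent in the second phase. Dividing the rate of reagent use by the reagent still waiting then leaves a quotient with no time in it, the uptake coefficient κ.

We count reagent used as target plus two for each substrate gone beyond target, our own assumption. In the blue run at 1.50 h, that leaves 43.5% of the charge waiting, so κ = 0.555 h⁻¹.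

Our flask should start near 0.245 M h⁻¹. We reckon with one slowing of this rate, the shrinking of what waits, and by 2.5 h that cuts the rate to 25.0% of the start, about a quarter. The reagent built into products then comes to 78.8% of the substrate charged. That figure ties the two answers without splitting them: conversion counted double, minus target, should equal it.

The forecast, “Stepping through in half-hours”, gave 55% target and 66% reacted.

The flask gives 48.7% target with 62.0% reacted.

    2 substrate → self-condensation product (k = 5.80 × 10⁻⁷ L mol⁻¹ s⁻¹)
    reagent in the reaction phase + target → over-reacted product (k = 0.00210 L mol⁻¹ s⁻¹)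
    substrate + reagent in the reaction phase ⇌ target (K = 64.0 L mol⁻¹, k = 0.0210 L mol⁻¹ s⁻¹)
    reagent in the reaction phase → decomposed reagent (k = 4.00 × 10⁻⁵ s⁻¹)
    reagent in the reaction phase ⇌ reagent in the second phase, rate k5*([reagent in the reaction phase] - [reagent in the second phase]/K5) per volume of the first phase (partition coefficient = 0.560, kL = 4.80 × 10⁻⁵ s⁻¹)

Conversion counted double, minus target, is 75.3% against our 78.8%, and the flask's reagent in the second phase stands at 22.3% of its charge against our 25.0%. Left until 4.0 h, the neighbouring flask should keep 10.9% of its charge by κ, and it holds 9.61%.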